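## Structural features

The target (33) is an achiral tetracycle: two benzene rings, ring A and ring B, are bridged by the ether oxygen O5 and by the two-carbon unit C10=C11 to form the central oxepine, ring C, and a 2,2-dimethyl-2H-pyran, ring D (O1', C2', C3', C4'), is fused across C10–C11 with its oxygen on C10. Ring A carries C11, a prenyl group para to O5 and a free hydroxyl ortho to that prenyl group; ring B (atoms B1 to B6) carries O5 on B1, a free hydroxyl on B3 and C10 on B6, so it is a resorcinol unit with a carbon substituent para to the hydroxyl. There are no stereocentres, so none stand next to each other; the only one met on the way, C10 of 18–26, is racemic and is erased by oxidation. The fragile parts are the cyclic dienol ether O1'–C10=C11–C4'=C3', which sits on an electron-rich arene, is open to acid-induced hydrolysis and is in thermal equilibrium with its ring-open dienone; the ortho-prenylphenol of ring A, which cyclises to a chroman under acid and is easily oxidised; and the two phenols. The real difficulty is the unsymmetrical seven-membered diaryl ether: the two arenes are substituted differently, oxygen must sit on C10 and not on C11, and ring C is the hardest ring to close. The key step exploits the oxygenation pattern of ring B: an oxygen substituent on B1 meta to a hydroxyl on B3, with carbon on B6, is what a vinylketene and an ynol ether give on benzannulation. Because the ynol ether oxygen is O5, already bonded to ring A, and the ketene α-carbon is joined to ring A through C10 and C11, the event that makes ring B also closes ring C.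

## Logic of the disconnections

33 from 32. Only the two aryl O–Si bonds are cut. Ending with a fluoride-labile group on both phenols keeps acid away from ring D and from the ortho-prenylphenol. The gain in skeleton is nil, the gain in safety is large. The demand is that both phenols carry the same silyl group at the end, which fixes the ring A protecting group from step 4 onward.

32 from 27 and 28. Ring D is opened at O1'–C2' (retro-oxa-6π) to dienone 31, which is cut at C11=C4' (retro-aldol condensation). Five carbons and one ring are removed, and the ketone left has C11 as its only enolisable position. The forward step must deliver the Z-dienone, or let E and Z equilibrate so that ring closure drains the mixture.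

27 from 24 (through 26 and 25). No skeletal bond is cut: the C10 carbonyl is traced to a silyl-protected C10 alcohol and the ring B silyl ether to a free phenol. The reason is that the key step delivers C10 at the alcohol level and ring B as a free phenol. The demand is a C10 silyl ether that can be removed without touching aryl silyl ethers, hence triethylsilyl on C10 against triisopropylsilyl on the phenols.

24 from 19. Four bonds are cut: B3–B4 (retro-6π), B6–B1 and B3–B2 (retro-(2+2)) and B6–B5 (retro-Wolff). Rings B and C vanish together and a tricycle becomes one arene with an acyclic chain; the 1,3-oxygenation of ring B and the position of O5 make the cut legitimate. The forward step demands that the vinylketene reaches its own ynol ether across a five-atom tether faster than anything else, and that C10 carries no group able to trap the ketene.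

19 from 14 and 17 (through 18). The C10–B6 bond is cut as an aldol addition of a metallated diazo ketone to an arylacetaldehyde. This separates the fully substituted ring A from a four-carbon diazo enone. The demand is that the aldehyde already contains the ynol ether, so everything after its formation must be non-acidic, and the adduct must be silylated at once against retro-aldol cleavage.

17 from 15. The C=N2 bond is cut (diazo transfer by way of 16). The gain is a commercial four-carbon enone. The demand is low-temperature enolisation of a vinyl ketone that polymerises easily.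

14 from 7 (through 13, 10 and 8). The ynol ether is taken back to the dichlorovinyl ether, and the C10–C11 bond is cut so that C10 comes from a one-carbon Wittig reagent and C11 from the formyl carbon of 7. The strong base needed for the ynol ether does not tolerate an aldehyde, and the ynol ether does not tolerate acid, so the chain is carried as a primary alcohol and oxidised last under buffered conditions. The demands are hydroboration of the styrene in preference to the prenyl alkene, and survival of the aryl silyl ether toward organolithium.

7 from 1, 2 and 4 (through 6, 5 and 3). The ring A C5–prenyl bond is traced to the O–prenyl bond of 5 by a 1,3-shift; the aryl O–vinyl bond leads to 4 and the O–prenyl bond to 2. The prenyl ether shields the 4-hydroxyl while the hydrogen-bonded 2-hydroxyl reacts with 4 under hot carbonate, conditions under which an aryl silyl ether para to a formyl group would be at risk. Its migration to carbon then frees the hydroxyl for silylation, so all three ring A substituents are placed from 1 without a separate protection and deprotection. The demand is migration to C5 and not to C3.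

## Other disconnections considered

Alternative 1: The cut is the C11–ring A bond, traced back to a C9–aryl bond of the symmetric 3,6-dimethoxy-9-methylenexanthene A1. In the forward step PhI(OH)OTs (a trivalent iodine reagent) in methanol adds to the exocyclic alkene and one aryl group shifts from C9 to the methylene carbon as iodobenzene departs, which would give 3,7-dimethoxydibenzo[b,f]oxepin-10(11H)-one A2.
- In its favour: A1 is cheap and symmetric, so there is no question of which aryl migrates; the ketone appears directly on C10; and the oxidative 1,2-aryl shift is a well-established reaction type.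
- Against it here: symmetry is the problem. A2 has the same methoxy group on both rings, whereas 33 needs a prenyl group on ring A only. A late C-prenylation would have to choose among four positions ortho to oxygen, C11 and the oxygens themselves. Two aryl methyl ethers would also have to be cleaved with a strong Lewis acid before any prenyl group or ring D is present.
- Comparison: on structure the chosen plan is better, since the prenyl group comes in with the ring A building block and the two arenes are never equivalent. On mechanism the alternative is the better one, because its key step rests on closer precedent than an intramolecular benzannulation. On step economy it is also better as far as the oxepinone core is concerned, but that lead is spent on the unsolved desymmetrisation.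

Alternative 2: The cut is the O1'–C2' bond together with a change of oxidation level: ring D is taken back to the 11-prenyl ketone A3, a dipivalate. In the forward step DDQ removes hydride from the allylic CH2 of the C11 prenyl group of the enolised ketone, and the resulting 11-alkylidene dienone closes by oxa-6π electrocyclisation to the target's dipivalate A4.
- In its favour: it follows the likely biogenesis; the C11 substituent is introduced by simple enolate alkylation instead of with an enolisable enal; and the neutral oxidative conditions tolerate ester protecting groups.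
- Against it here: A3 holds two prenyl groups, and the one on ring A also has a benzylic, allylic CH2 that DDQ could attack. The electron-rich ring D may be oxidised further. The cut also says nothing about how rings B and C are made.
- Comparison: it is an end-game variant and not a rival to the key step. It reaches the same dienone as step 16 and closes it the same way, so on the mechanism of ring closure the two are equal. It needs two operations where step 16 needs one. It is the better plan in freedom of protecting group, while the chosen plan keeps an oxidant away from the ring A prenyl group.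

Alternative 3: The cuts are C11–C4' and C10–O1' at once, leading back to the diaryl alkyne A5 and prenal 28. In the forward step AgSbF6 (monovalent silver) would promote carbonyl–alkyne metathesis through an oxetene that opens to the (E)-aryl dienone A6. Double-bond isomerisation with oxa-6π closure, and a metal-mediated C–O coupling between the ring B ortho-oxygen and the ring A bromide, would then complete 33.
- In its favour: it is convergent, since A5 comes from two arenes by alkyne coupling. The electron-rich 2,4-dioxygenated arene should steer oxygen to C10. The whole carbon frame of ring D arrives in one step.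
- Against it here: intermolecular metathesis of a diaryl alkyne with an enolisable, acid-sensitive enal has little precedent. A cationic Lewis acid meets a prenyl group and silyl ethers. The regiochemical bias is between two electron-rich arenes. A6 is the E isomer and must isomerise before it can close. Ring C is left for a late diaryl ether coupling next to the sensitive pyran.
- Comparison: on step economy the alternative is better (shorter and convergent). On mechanism the two key steps are equal, as both go beyond close precedent. On structure the chosen plan is stronger: it makes the O5–aryl bond early by robust phenol chemistry, closes ring C in the key event and keeps metals and Lewis acids away from ring D.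

Key step: step 12

Remark on the chemistry: prenyl = 3-methylbut-2-en-1-yl, TIPS = triisopropylsilyl, TES = triethylsilyl; 18–26 are racemic at C10 with one enantiomer drawn; ring A is carried as a TIPS ether and C10–OH as a TES ether so that the route ends with fluoride instead of acid.

## Route

Step 1
Reactants: 1 2,4-dihydroxybenzaldehyde; 2 1-bromo-3-methylbut-2-ene (prenyl bromide)
Product: 3 2-hydroxy-4-(prenyloxy)benzaldehyde
Conditions: K2CO3 (1.0 equiv), acetone, 56 °C
Reagents that add atoms: none
Why: Williamson etherification; the 2-hydroxyl is held in a hydrogen bond to the formyl group, so the free and more acidic 4-hydroxyl is alkylated selectively with one equivalent of base.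

Step 2
Reactants: 3 2-hydroxy-4-(prenyloxy)benzaldehyde; 4 trichloroethylene
Product: 5 2-[(E)-1,2-dichloroethenyloxy]-4-(prenyloxy)benzaldehyde
Conditions: K2CO3, DMF, 70 °C
Reagents that add atoms: none
Why: Carbonate generates dichloroacetylene from 4 at low stationary concentration and the phenoxide adds to it with anti protonation, the standard entry to (E)-1,2-dichlorovinyl aryl ethers; the prenyl ether is inert and shields the other hydroxyl.

Step 3
Reactants: 5 2-[(E)-1,2-dichloroethenyloxy]-4-(prenyloxy)benzaldehyde
Product: 6 2-[(E)-1,2-dichloroethenyloxy]-4-hydroxy-5-prenylbenzaldehyde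
Conditions: montmorillonite K10 clay (acid-treated aluminosilicate, Al2Si4O10(OH)2·nH2O), CH2Cl2, 0 °C
Reagents that add atoms: none
Why: Acid-clay-promoted 1,3 oxygen-to-carbon prenyl shift of an aryl prenyl ether through a tight prenyl cation–phenol pair; C5 should be preferred to C3, which is flanked by two oxygen substituents, and the low temperature limits chroman formation.

Step 4
Reactants: 6 2-[(E)-1,2-dichloroethenyloxy]-4-hydroxy-5-prenylbenzaldehyde
Product: 7 2-[(E)-1,2-dichloroethenyloxy]-5-prenyl-4-(triisopropylsilyloxy)benzaldehyde
Conditions: i-Pr3SiCl, imidazole, DMF, 23 °C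
Reagents that add atoms: chlorotriisopropylsilane, CC(C)[Si](Cl)(C(C)C)C(C)C
Why: Silylation of an acidic phenol; the TIPS ether withstands ylide, borane, organolithium and amide bases and is cleaved by fluoride at the end.

Step 5
Reactants: 7 2-[(E)-1,2-dichloroethenyloxy]-5-prenyl-4-(triisopropylsilyloxy)benzaldehyde
Product: 8 1-[(E)-1,2-dichloroethenyloxy]-2-ethenyl-4-prenyl-5-(triisopropylsilyloxy)benzene
Conditions: Ph3PCH3Br, KN(SiMe3)2, THF, 0 °C
Reagents that add atoms: methyltriphenylphosphonium bromide, C[P+](c1ccccc1)(c1ccccc1)c1ccccc1.[Br-]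
Why: Wittig methylenation of a non-enolisable aryl aldehyde; the new carbon becomes C10.

Step 6
Reactants: 8 1-[(E)-1,2-dichloroethenyloxy]-2-ethenyl-4-prenyl-5-(triisopropylsilyloxy)benzene
Product: 10 2-[2-((E)-1,2-dichloroethenyloxy)-5-prenyl-4-(triisopropylsilyloxy)phenyl]ethan-1-ol, via organoborane 9 (not isolated)
Conditions: 9-BBN, THF, 0 → 23 °C; then NaBO3·4H2O, H2O, 23 °C
Reagents that add atoms: sodium perborate tetrahydrate, [Na+].[Na+].O[B-]1(O)OO[B-](O)(O)OO1.O.O.O.O.O.O
Why: Anti-Markovnikov hydroboration–oxidation; 9-BBN adds to the monosubstituted styrene far faster than to the trisubstituted prenyl alkene or the electron-poor dichlorovinyl ether, and perborate oxidises the borane without strong alkali, which spares the aryl silyl ether.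

Step 7
Reactants: 10 2-[2-((E)-1,2-dichloroethenyloxy)-5-prenyl-4-(triisopropylsilyloxy)phenyl]ethan-1-ol
Product: 13 2-[2-(ethynyloxy)-5-prenyl-4-(triisopropylsilyloxy)phenyl]ethan-1-ol, via chloroethynyl ether 11 (not isolated), via lithium acetylide 12 (not isolated)
Conditions: n-BuLi (3.3 equiv), THF, −78 → −40 °C; then H2O, −78 °C
Reagents that add atoms: none
Why: Standard dichlorovinyl ether route to ynol ethers: after the hydroxyl is deprotonated, n-BuLi removes the vinylic hydrogen, chloride is lost to give 11, and chlorine–lithium exchange gives 12, which is protonated on quenching. The substrate has no electrophilic group, and the TIPS ether resists n-BuLi at low temperature.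

Step 8
Reactants: 13 2-[2-(ethynyloxy)-5-prenyl-4-(triisopropylsilyloxy)phenyl]ethan-1-ol
Product: 14 2-[2-(ethynyloxy)-5-prenyl-4-(triisopropylsilyloxy)phenyl]acetaldehyde
Conditions: Dess–Martin periodinane, pyridine, CH2Cl2, 0 °C
Reagents that add atoms: none
Why: Dess–Martin oxidation under buffered, non-acidic conditions, as the aryl ynol ether requires; the arylacetaldehyde is used at once.

Step 9
Reactants: 15 but-3-en-2-one
Product: 17 1-diazobut-3-en-2-one, via trifluoroacetyl diketone 16 (not isolated)
Conditions: LiN(SiMe3)2, THF, −78 °C; CF3CO2CH2CF3; aq. HCl work-up; then MsN3, Et3N, H2O, MeCN, 23 °C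
Reagents that add atoms: methanesulfonyl azide, CS(=O)(=O)N=[N+]=[N-]
Why: Detrifluoroacetylative diazo transfer, the standard route to α'-diazo α,β-enones: kinetic enolisation at the methyl group, trifluoroacetylation to 16, then diazo transfer with loss of the trifluoroacetyl group. The product is kept cold and in solution.

Step 10
Reactants: 17 1-diazobut-3-en-2-one; 14 2-[2-(ethynyloxy)-5-prenyl-4-(triisopropylsilyloxy)phenyl]acetaldehyde
Product: 18 rac-4-diazo-6-[2-(ethynyloxy)-5-prenyl-4-(triisopropylsilyloxy)phenyl]-5-hydroxyhex-1-en-3-one
Conditions: LiN(i-Pr)2, THF, −78 °C; then 14; AcOH, −78 °C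
Reagents that add atoms: none
Why: Aldol-type addition of a lithiated α-diazo ketone to an aldehyde; the diazo-stabilised anion is weakly basic and should add at −78 °C faster than it enolises the arylacetaldehyde. The C10 stereocentre forms racemic, which is of no consequence.

Step 11
Reactants: 18 rac-4-diazo-6-[2-(ethynyloxy)-5-prenyl-4-(triisopropylsilyloxy)phenyl]-5-hydroxyhex-1-en-3-one
Product: 19 rac-4-diazo-6-[2-(ethynyloxy)-5-prenyl-4-(triisopropylsilyloxy)phenyl]-5-(triethylsilyloxy)hex-1-en-3-one
Conditions: Et3SiCl, imidazole, DMF, 0 °C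
Reagents that add atoms: chlorotriethylsilane, CC[Si](Cl)(CC)CC
Why: Silylation blocks retro-aldol cleavage and removes the hydroxyl that could trap the ketene as a β-lactone; TES can later be cleaved with aqueous acetic acid beside aryl TIPS ethers.

Step 12
Reactants: 19 rac-4-diazo-6-[2-(ethynyloxy)-5-prenyl-4-(triisopropylsilyloxy)phenyl]-5-(triethylsilyloxy)hex-1-en-3-one
Product: 24 rac-2-prenyl-10-(triethylsilyloxy)-3-(triisopropylsilyloxy)-10,11-dihydrodibenzo[b,f]oxepin-7-ol, via vinylketene 20 (not isolated), via cyclobutenone 21 (not isolated), via dienylketene 22 (not isolated), via cyclohexadienone 23 (not isolated)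
Conditions: hν (365 nm), degassed ClCH2CH2Cl (0.005 M), 23 °C; then 80 °C in the dark
Reagents that add atoms: none
Why: Proposed new method: near-UV excitation of the α-diazo enone 19 expels N2 with Wolff migration of the vinyl group (B6–B5) to give vinylketene 20; the nucleophilic terminal carbon B2 of the aryl ynol ether then attacks the ketene carbonyl carbon (the future B3) while the ketene α-carbon B6 bonds to the oxygen-bearing B1, a polar (2+2) cycloaddition that gives alkoxycyclobutenone 21 and closes the seven-membered ring C through the B6–B1 bond, with alkyne carbon B2 left outside that ring. At 80 °C the strained 21 should open by 4π electrocyclic cleavage of B3–B6 to dienylketene 22, and because the new B1=B6 double bond lies inside ring C the ketenyl and vinyl groups can only be cis, so thermal disrotatory 6π electrocyclisation (B3–B4) closes ring B to dienone 23, which tautomerises to phenol 24. The closest known reaction is the intermolecular photochemical Wolff variant of the Danheiser benzannulation of α-diazo enones with alkoxy- and silyloxyalkynes, together with intramolecular ketene–alkyne (2+2) cycloadditions over shorter tethers; the tether and the seven-membered ring are what is new. The step needs a single regiochemistry of cycloaddition, and this is secured twice: by the polarisation of the ynol ether and by the C11–C10 tether, which lets only B1 reach B6. No lasting stereocentre is created, since C10 is untouched and the quaternary B6 of 21 becomes aromatic. High dilution disfavours ketene dimerisation and capture by the product phenol, the aryl ynol ether has no β-hydrogen for retro-ene cleavage on heating, and any 20 that closes to its own cyclobutenone reopens at 80 °C.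

Step 13
Reactants: 24 rac-2-prenyl-10-(triethylsilyloxy)-3-(triisopropylsilyloxy)-10,11-dihydrodibenzo[b,f]oxepin-7-ol
Product: 25 rac-2-prenyl-10-(triethylsilyloxy)-3,7-bis(triisopropylsilyloxy)-10,11-dihydrodibenzo[b,f]oxepine
Conditions: i-Pr3SiCl, imidazole, DMF, 23 °C
Reagents that add atoms: chlorotriisopropylsilane, CC(C)[Si](Cl)(C(C)C)C(C)C
Why: Phenol silylation; it guards the ring B phenol against oxidation in step 15 and O-sulfonylation in step 16 and makes the two phenol protecting groups identical.

Step 14
Reactants: 25 rac-2-prenyl-10-(triethylsilyloxy)-3,7-bis(triisopropylsilyloxy)-10,11-dihydrodibenzo[b,f]oxepine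
Product: 26 rac-2-prenyl-3,7-bis(triisopropylsilyloxy)-10,11-dihydrodibenzo[b,f]oxepin-10-ol
Conditions: AcOH/THF/H2O (3:1:1), 23 °C
Reagents that add atoms: none
Why: Selective solvolysis of the secondary alkyl TES ether; aryl TIPS ethers are stable to aqueous acetic acid, and so weak an acid should not ionise the benzylic C10–O bond.

Step 15
Reactants: 26 rac-2-prenyl-3,7-bis(triisopropylsilyloxy)-10,11-dihydrodibenzo[b,f]oxepin-10-ol
Product: 27 2-prenyl-3,7-bis(triisopropylsilyloxy)dibenzo[b,f]oxepin-10(11H)-one
Conditions: Dess–Martin periodinane, pyridine, CH2Cl2, 0 → 23 °C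
Reagents that add atoms: none
Why: Dess–Martin oxidation of a benzylic secondary alcohol; it removes the C10 stereocentre and leaves C11 as the only enolisable position.

Step 16
Reactants: 27 2-prenyl-3,7-bis(triisopropylsilyloxy)dibenzo[b,f]oxepin-10(11H)-one; 28 3-methylbut-2-enal
Product: 32 bis(triisopropylsilyl) ether of the target, via lithium aldolate 29 (not isolated), via allylic mesylate 30 (not isolated), via Z-dienone 31 (not isolated)
Conditions: LiN(SiMe3)2, THF, −78 °C; 28; MsCl, −78 → 0 °C; DBU, 0 → 40 °C
Reagents that add atoms: none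
Why: Directed aldol addition of the C11 lithium enolate to the enal carbonyl, mesylation of 29 and E1cB elimination give dienone 31, whose Z isomer closes ring D by oxa-6π electrocyclisation. DBU should also equilibrate the E and Z dienones so that ring closure drains the mixture; no stereocentre remains.

Step 17
Reactants: 32 bis(triisopropylsilyl) ether of the target
Product: 33 target
Conditions: Bu4NF, AcOH, THF, 0 °C, argon
Reagents that add atoms: none
Why: Fluoride cleavage of both aryl TIPS ethers; acetic acid buffering keeps the phenols protonated, and nothing acidic enough to open ring D or cyclise the ortho-prenylphenol is present.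

## Compound list

1 | 2,4-dihydroxybenzaldehyde | O=Cc1ccc(O)cc1O | starting material
2 | 1-bromo-3-methylbut-2-ene (prenyl bromide) | CC(C)=CCBr | starting material
3 | 2-hydroxy-4-(prenyloxy)benzaldehyde | CC(C)=CCOc1ccc(C=O)c(O)c1 | intermediate
4 | trichloroethylene | ClC=C(Cl)Cl | starting material
5 | 2-[(E)-1,2-dichloroethenyloxy]-4-(prenyloxy)benzaldehyde | CC(C)=CCOc1ccc(C=O)c(O/C(Cl)=C\Cl)c1 | intermediate
6 | 2-[(E)-1,2-dichloroethenyloxy]-4-hydroxy-5-prenylbenzaldehyde | CC(C)=CCc1cc(C=O)c(O/C(Cl)=C\Cl)cc1O | intermediate
7 | 2-[(E)-1,2-dichloroethenyloxy]-5-prenyl-4-(triisopropylsilyloxy)benzaldehyde | CC(C)=CCc1cc(C=O)c(O/C(Cl)=C\Cl)cc1O[Si](C(C)C)(C(C)C)C(C)C | intermediate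
8 | 1-[(E)-1,2-dichloroethenyloxy]-2-ethenyl-4-prenyl-5-(triisopropylsilyloxy)benzene | C=Cc1cc(CC=C(C)C)c(O[Si](C(C)C)(C(C)C)C(C)C)cc1O/C(Cl)=C\Cl | intermediate
9 | 9-{2-[2-((E)-1,2-dichloroethenyloxy)-5-prenyl-4-(triisopropylsilyloxy)phenyl]ethyl}-9-borabicyclo[3.3.1]nonane | CC(C)=CCc1cc(CCB2C3CCCC2CCC3)c(O/C(Cl)=C\Cl)cc1O[Si](C(C)C)(C(C)C)C(C)C | intermediate
10 | 2-[2-((E)-1,2-dichloroethenyloxy)-5-prenyl-4-(triisopropylsilyloxy)phenyl]ethan-1-ol | CC(C)=CCc1cc(CCO)c(O/C(Cl)=C\Cl)cc1O[Si](C(C)C)(C(C)C)C(C)C | intermediate
11 | lithium 2-[2-(chloroethynyloxy)-5-prenyl-4-(triisopropylsilyloxy)phenyl]ethoxide | [Li]OCCc1cc(CC=C(C)C)c(O[Si](C(C)C)(C(C)C)C(C)C)cc1OC#CCl | intermediate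
12 | lithium 2-[2-(lithioethynyloxy)-5-prenyl-4-(triisopropylsilyloxy)phenyl]ethoxide | [Li]OCCc1cc(CC=C(C)C)c(O[Si](C(C)C)(C(C)C)C(C)C)cc1OC#C[Li] | intermediate
13 | 2-[2-(ethynyloxy)-5-prenyl-4-(triisopropylsilyloxy)phenyl]ethan-1-ol | OCCc1cc(CC=C(C)C)c(O[Si](C(C)C)(C(C)C)C(C)C)cc1OC#C | intermediate
14 | 2-[2-(ethynyloxy)-5-prenyl-4-(triisopropylsilyloxy)phenyl]acetaldehyde | O=CCc1cc(CC=C(C)C)c(O[Si](C(C)C)(C(C)C)C(C)C)cc1OC#C | intermediate
15 | but-3-en-2-one | C=CC(C)=O | starting material
16 | 1,1,1-trifluorohex-5-ene-2,4-dione | C=CC(=O)CC(=O)C(F)(F)F | intermediate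
17 | 1-diazobut-3-en-2-one | C=CC(=O)C=[N+]=[N-] | intermediate
18 | rac-4-diazo-6-[2-(ethynyloxy)-5-prenyl-4-(triisopropylsilyloxy)phenyl]-5-hydroxyhex-1-en-3-one (one enantiomer drawn) | C=CC(=O)C(=[N+]=[N-])[C@H](O)Cc1cc(CC=C(C)C)c(O[Si](C(C)C)(C(C)C)C(C)C)cc1OC#C | intermediate
19 | rac-4-diazo-6-[2-(ethynyloxy)-5-prenyl-4-(triisopropylsilyloxy)phenyl]-5-(triethylsilyloxy)hex-1-en-3-one (one enantiomer drawn) | C=CC(=O)C(=[N+]=[N-])[C@H](O[Si](CC)(CC)CC)Cc1cc(CC=C(C)C)c(O[Si](C(C)C)(C(C)C)C(C)C)cc1OC#C | intermediate
20 | vinylketene: rac-2-ethenyl-4-[2-(ethynyloxy)-5-prenyl-4-(triisopropylsilyloxy)phenyl]-3-(triethylsilyloxy)but-1-en-1-one | C=CC(=C=O)[C@H](O[Si](CC)(CC)CC)Cc1cc(CC=C(C)C)c(O[Si](C(C)C)(C(C)C)C(C)C)cc1OC#C | intermediate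
21 | cyclobutenone fused to ring C at B1–B6: four-membered ring B3(=O)–B2H=B1(O5)–B6(ethenyl), B6 configuration undefined | C=CC12C(=O)C=C1Oc1cc(O[Si](C(C)C)(C(C)C)C(C)C)c(CC=C(C)C)cc1C[C@H]2O[Si](CC)(CC)CC | intermediate
22 | dienylketene: rac-3-ethenyl-2-(2-oxoethenyl)-7-prenyl-4-(triethylsilyloxy)-8-(triisopropylsilyloxy)-4,5-dihydro-1-benzoxepine | O=C=CC1=C(C=C)[C@H](O[Si](CC)(CC)CC)Cc2cc(CC=C(C)C)c(O[Si](C(C)C)(C(C)C)C(C)C)cc2O1 | intermediate
23 | cyclohexa-2,4-dienone tautomer of 24 (carbonyl at B3, CH2 at B4) | O=C1CC=C2C(=C1)Oc1cc(O[Si](C(C)C)(C(C)C)C(C)C)c(CC=C(C)C)cc1C[C@H]2O[Si](CC)(CC)CC | intermediate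
24 | rac-2-prenyl-10-(triethylsilyloxy)-3-(triisopropylsilyloxy)-10,11-dihydrodibenzo[b,f]oxepin-7-ol (one enantiomer drawn) | CC(C)=CCc1cc2c(cc1O[Si](C(C)C)(C(C)C)C(C)C)Oc1cc(O)ccc1[C@H](O[Si](CC)(CC)CC)C2 | intermediate
25 | rac-2-prenyl-10-(triethylsilyloxy)-3,7-bis(triisopropylsilyloxy)-10,11-dihydrodibenzo[b,f]oxepine | CC(C)=CCc1cc2c(cc1O[Si](C(C)C)(C(C)C)C(C)C)Oc1cc(O[Si](C(C)C)(C(C)C)C(C)C)ccc1[C@H](O[Si](CC)(CC)CC)C2 | intermediate
26 | rac-2-prenyl-3,7-bis(triisopropylsilyloxy)-10,11-dihydrodibenzo[b,f]oxepin-10-ol | CC(C)=CCc1cc2c(cc1O[Si](C(C)C)(C(C)C)C(C)C)Oc1cc(O[Si](C(C)C)(C(C)C)C(C)C)ccc1[C@H](O)C2 | intermediate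
27 | 2-prenyl-3,7-bis(triisopropylsilyloxy)dibenzo[b,f]oxepin-10(11H)-one | CC(C)=CCc1cc2c(cc1O[Si](C(C)C)(C(C)C)C(C)C)Oc1cc(O[Si](C(C)C)(C(C)C)C(C)C)ccc1C(=O)C2 | intermediate
28 | 3-methylbut-2-enal | CC(C)=CC=O | starting material
29 | lithium 3-methyl-1-[10-oxo-2-prenyl-3,7-bis(triisopropylsilyloxy)-10,11-dihydrodibenzo[b,f]oxepin-11-yl]but-2-en-1-olate (racemic diastereomer mixture) | CC(C)=CC(O[Li])C1C(=O)c2ccc(O[Si](C(C)C)(C(C)C)C(C)C)cc2Oc2cc(O[Si](C(C)C)(C(C)C)C(C)C)c(CC=C(C)C)cc21 | intermediate
30 | methanesulfonate of the aldol from 27 and 28 (racemic diastereomer mixture) | CC(C)=CC(OS(C)(=O)=O)C1C(=O)c2ccc(O[Si](C(C)C)(C(C)C)C(C)C)cc2Oc2cc(O[Si](C(C)C)(C(C)C)C(C)C)c(CC=C(C)C)cc21 | intermediate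
31 | (11Z)-11-(3-methylbut-2-en-1-ylidene)-2-prenyl-3,7-bis(triisopropylsilyloxy)dibenzo[b,f]oxepin-10(11H)-one | CC(C)=C/C=C1\C(=O)c2ccc(O[Si](C(C)C)(C(C)C)C(C)C)cc2Oc2cc(O[Si](C(C)C)(C(C)C)C(C)C)c(CC=C(C)C)cc21 | intermediate
32 | bis(triisopropylsilyl) ether of the target | CC(C)=CCc1cc2c(cc1O[Si](C(C)C)(C(C)C)C(C)C)Oc1cc(O[Si](C(C)C)(C(C)C)C(C)C)ccc1C1=C2C=CC(C)(C)O1 | intermediate
33 | target | CC(C)=CCc1cc2c(cc1O)Oc1cc(O)ccc1C1=C2C=CC(C)(C)O1 | target

## Step count and risks

Total: 17 steps. Longest linear sequence: 16 steps (steps 1–8 and 10–17); step 9 is a one-step branch.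

**Step 12 (key step).** Two processes are most likely to go wrong. One is a 1,2-hydride shift from C10 to the carbene centre, which competes with vinyl migration because the silyloxy group activates the C10–H bond. The other is intermolecular consumption of the ketene (dimerisation, or acylation of the product phenol) if the seven-membered (2+2) closure is slow.

The fallback uses known chemistry, sets out from 13 and 17 and returns at 27. It makes ring B by the established intermolecular form of the benzannulation and closes ring C by a classical acylation.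
- Alcohol 13 is silylated (Et3SiCl, imidazole) to the primary triethylsilyl ether F1.
- Irradiation of 17 (excess, 365 nm) with F1, followed by warming to 80 °C, should give the 3-aryloxyphenol F2, in which B6 carries hydrogen.
- Silylation (i-Pr3SiCl, imidazole) gives the bis(triisopropylsilyl) ether F3, and aqueous acetic acid frees the primary alcohol F4.
- TEMPO with PhI(OAc)2 in aqueous MeCN gives the arylacetic acid F5, and (COCl)2 with a trace of DMF gives the acid chloride F6.
- SnCl4 at −78 °C then closes ring C by Friedel–Crafts acylation at B6, the position para to the silyloxy group and the only unhindered one the chain can reach. This gives 27 and leaves steps 16 and 17 unchanged.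

**Step 3.** The shift may lack positional selectivity (C3 against C5). The prenyl group may be lost by ionisation without recombination. The new ortho-prenylphenol may cyclise onto its alkene under the acid.

The fallback sets out from 1 and returns at 6; it fixes the position by bromination and cross-coupling.
- Br2 in AcOH gives 5-bromo-2,4-dihydroxybenzaldehyde F7.
- Selective 4-O-alkylation (MeOCH2Cl, i-Pr2NEt) gives the methoxymethyl ether F8.
- Stille coupling with Bu3SnCH2CH=CMe2 and Pd(PPh3)4 (zerovalent palladium) in DMF gives the 5-prenyl aldehyde F9.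
- Reaction with 4 (K2CO3, DMF, 70 °C) gives the dichlorovinyl ether F10.
- Dilute HCl in MeOH at 23 °C removes the acetal, which is harmless at this early stage, and gives 6.

**Step 9 (and its use in step 10).** Enolisation of the vinyl ketone may trigger anionic oligomerisation. The small diazo enone may react with itself, including by conjugate self-addition once it is metallated.

The fallback sets out from 14 and returns at 19; it builds the enone after the aldol step.
- The lithium enolate of N-methoxy-N-methylacetamide (LiN(i-Pr)2, THF, −78 °C) adds to 14 to give the β-hydroxy amide F11.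
- Et3SiCl and imidazole give its triethylsilyl ether F12.
- CH2=CHMgBr (excess, since the ynol ether C–H is deprotonated and restored on work-up) gives the vinyl ketone F13.
- LiN(SiMe3)2 and CF3CO2CH2CF3 give the trifluoroacetyl diketone F14, which MsN3 and Et3N convert into 19.

**Step 16.** The allylic mesylate may eliminate toward a methyl group instead of toward C11. The aldolate may revert. The E-dienone may accumulate if it does not equilibrate to the Z isomer that can close.

The fallback sets out from 27 and returns at 32; it reaches the same dienone by oxidation instead of condensation.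
- The C11 lithium enolate (LiN(SiMe3)2, THF, −78 °C) is alkylated with 2 to give the 11-prenyl ketone F15.
- DDQ in benzene at 80 °C should remove hydride from the allylic CH2 of the new prenyl group of the enol, giving 31, which closes to 32.

## Further compounds

F1 | step 12 | triethyl{2-[2-(ethynyloxy)-5-prenyl-4-(triisopropylsilyloxy)phenyl]ethoxy}silane | CC[Si](CC)(CC)OCCc1cc(CC=C(C)C)c(O[Si](C(C)C)(C(C)C)C(C)C)cc1OC#C
F2 | step 12 | 3-{4-prenyl-2-[2-(triethylsilyloxy)ethyl]-5-(triisopropylsilyloxy)phenoxy}phenol | CC[Si](CC)(CC)OCCc1cc(CC=C(C)C)c(O[Si](C(C)C)(C(C)C)C(C)C)cc1Oc1cccc(O)c1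
F3 | step 12 | triisopropylsilyl ether of F2 | CC[Si](CC)(CC)OCCc1cc(CC=C(C)C)c(O[Si](C(C)C)(C(C)C)C(C)C)cc1Oc1cccc(O[Si](C(C)C)(C(C)C)C(C)C)c1
F4 | step 12 | 2-{5-prenyl-4-(triisopropylsilyloxy)-2-[3-(triisopropylsilyloxy)phenoxy]phenyl}ethan-1-ol | OCCc1cc(CC=C(C)C)c(O[Si](C(C)C)(C(C)C)C(C)C)cc1Oc1cccc(O[Si](C(C)C)(C(C)C)C(C)C)c1
F5 | step 12 | {5-prenyl-4-(triisopropylsilyloxy)-2-[3-(triisopropylsilyloxy)phenoxy]phenyl}acetic acid | OC(=O)Cc1cc(CC=C(C)C)c(O[Si](C(C)C)(C(C)C)C(C)C)cc1Oc1cccc(O[Si](C(C)C)(C(C)C)C(C)C)c1
F6 | step 12 | acid chloride of F5 | O=C(Cl)Cc1cc(CC=C(C)C)c(O[Si](C(C)C)(C(C)C)C(C)C)cc1Oc1cccc(O[Si](C(C)C)(C(C)C)C(C)C)c1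
F7 | step 3 | 5-bromo-2,4-dihydroxybenzaldehyde | O=Cc1cc(Br)c(O)cc1O
F8 | step 3 | 5-bromo-2-hydroxy-4-(methoxymethoxy)benzaldehyde | COCOc1cc(O)c(C=O)cc1Br
F9 | step 3 | 2-hydroxy-4-(methoxymethoxy)-5-prenylbenzaldehyde | COCOc1cc(O)c(C=O)cc1CC=C(C)C
F10 | step 3 | 2-[(E)-1,2-dichloroethenyloxy]-4-(methoxymethoxy)-5-prenylbenzaldehyde | COCOc1cc(O/C(Cl)=C\Cl)c(C=O)cc1CC=C(C)C
F11 | step 9 | rac-4-[2-(ethynyloxy)-5-prenyl-4-(triisopropylsilyloxy)phenyl]-3-hydroxy-N-methoxy-N-methylbutanamide (one enantiomer drawn) | CON(C)C(=O)C[C@H](O)Cc1cc(CC=C(C)C)c(O[Si](C(C)C)(C(C)C)C(C)C)cc1OC#C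
F12 | step 9 | triethylsilyl ether of F11 | CON(C)C(=O)C[C@H](O[Si](CC)(CC)CC)Cc1cc(CC=C(C)C)c(O[Si](C(C)C)(C(C)C)C(C)C)cc1OC#C
F13 | step 9 | rac-6-[2-(ethynyloxy)-5-prenyl-4-(triisopropylsilyloxy)phenyl]-5-(triethylsilyloxy)hex-1-en-3-one | C=CC(=O)C[C@H](O[Si](CC)(CC)CC)Cc1cc(CC=C(C)C)c(O[Si](C(C)C)(C(C)C)C(C)C)cc1OC#C
F14 | step 9 | 4-(trifluoroacetyl) derivative of F13 | C=CC(=O)C(C(=O)C(F)(F)F)[C@H](O[Si](CC)(CC)CC)Cc1cc(CC=C(C)C)c(O[Si](C(C)C)(C(C)C)C(C)C)cc1OC#C
F15 | step 16 | rac-2,11-diprenyl-3,7-bis(triisopropylsilyloxy)dibenzo[b,f]oxepin-10(11H)-one | CC(C)=CCC1C(=O)c2ccc(O[Si](C(C)C)(C(C)C)C(C)C)cc2Oc2cc(O[Si](C(C)C)(C(C)C)C(C)C)c(CC=C(C)C)cc21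
A1 | alternative 1 | 3,6-dimethoxy-9-methylene-9H-xanthene | C=C1c2ccc(OC)cc2Oc2cc(OC)ccc12
A2 | alternative 1 | 3,7-dimethoxydibenzo[b,f]oxepin-10(11H)-one | COc1ccc2c(c1)Oc1cc(OC)ccc1C(=O)C2
A3 | alternative 2 | rac-10-oxo-2,11-diprenyl-10,11-dihydrodibenzo[b,f]oxepine-3,7-diyl dipivalate | CC(C)=CCc1cc2c(cc1OC(=O)C(C)(C)C)Oc1cc(OC(=O)C(C)(C)C)ccc1C(=O)C2CC=C(C)C
A4 | alternative 2 | dipivalate of the target | CC(C)=CCc1cc2c(cc1OC(=O)C(C)(C)C)Oc1cc(OC(=O)C(C)(C)C)ccc1C1=C2C=CC(C)(C)O1
A5 | alternative 3 | 5-bromo-4-{[2,4-bis(tert-butyldimethylsilyloxy)phenyl]ethynyl}-2-prenylphenyl pivalate | CC(C)=CCc1cc(C#Cc2ccc(O[Si](C)(C)C(C)(C)C)cc2O[Si](C)(C)C(C)(C)C)c(Br)cc1OC(=O)C(C)(C)C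
A6 | alternative 3 | (E)-aryl dienone, open form of the 5,6-diaryl-2,2-dimethyl-2H-pyran | CC(C)=CCc1cc(/C(C(=O)c2ccc(O[Si](C)(C)C(C)(C)C)cc2O[Si](C)(C)C(C)(C)C)=C\C=C(C)C)c(Br)cc1OC(=O)C(C)(C)C
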